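The synthesis rests on cutting the aryl–oxygen bond between the benzylic oxygen O7 and C3' of the allyl-bearing ring A. The precursor is an open threo 8-O-4' ether whose ring A is still the symmetric 4-allyl-2,6-dimethoxyphenoxy group of commercial methoxyeugenol. One-electron photooxidation reverses the polarity of this electron-rich ring. The C7 hydroxyl then displaces a methoxy group (lost as methanol) at C3' and closes the 1,4-dioxane ring in one redox-neutral operation, with both stereocentres untouched. The step exploits the two equivalent C–OMe carbons C3' and C5' that flank C4'. Either closure gives the same product, and the surviving methoxy group is that of the target. C8 stems from (S)-lactate, C7 from Felkin–Anh reduction.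

Key step: step 6

Remark: ring A is the allyl-bearing arene (C1' allyl, C4' bound to O8, C3' and C5' its oxygenated neighbours), ring B is the 4-oxygenated 3,5-dimethoxyphenyl ring, C7 is the benzylic carbon (bears O7) and C8 the methyl-bearing carbon (bears O8); compounds 1, 2 and 5 are assumed to be commercial.

Step 1
Reactants: 1 4-allyl-2,6-dimethoxyphenol (methoxyeugenol); 2 ethyl (S)-lactate
Product: 3 ethyl (2R)-2-(4-allyl-2,6-dimethoxyphenoxy)propanoate
Conditions: PPh3, DIAD, THF, 0 °C to rt
Reagents that add atoms: none
Why: Mitsunobu etherification, in which the phenol displaces the activated lactate hydroxyl in an SN2 process, so that (S) is inverted to (R) and C8 of the target is set.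

Step 2
Reactants: 3 ethyl (2R)-2-(4-allyl-2,6-dimethoxyphenoxy)propanoate
Product: 4 (2R)-2-(4-allyl-2,6-dimethoxyphenoxy)-N-methoxy-N-methylpropanamide
Conditions: MeNH(OMe)·HCl, iPrMgCl, THF, −20 to 0 °C; aq NH4Cl
Reagents that add atoms: N,O-dimethylhydroxylamine hydrochloride, CNOC.Cl
Why: Weinreb amide formation by aminolysis of the ester with the chloromagnesium amide made in situ, a low-temperature protocol that should leave the alpha-oxygenated stereocentre C8 intact.

Step 3
Reactants: 5 4-bromo-2,6-dimethoxyphenol
Product: 6 4-bromo-2,6-dimethoxyphenyl pivalate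
Conditions: PivCl, Et3N, DMAP (cat.), CH2Cl2, 0 °C to rt
Reagents that add atoms: pivaloyl chloride, CC(C)(C)C(=O)Cl
Why: DMAP-catalysed O-acylation of a phenol, giving an ester hindered enough for the organomagnesium and hydride steps that later also lowers the donor strength of ring B.

Step 4
Reactants: 6 4-bromo-2,6-dimethoxyphenyl pivalate; 4 (2R)-2-(4-allyl-2,6-dimethoxyphenoxy)-N-methoxy-N-methylpropanamide
Product: 8 4-[(2R)-2-(4-allyl-2,6-dimethoxyphenoxy)propanoyl]-2,6-dimethoxyphenyl pivalate, via arylmagnesium bromide 7 (not isolated)
Conditions: 6, Mg, LiCl, THF, 0 to 25 °C; then 4, −20 to 0 °C; aq NH4Cl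
Reagents that add atoms: magnesium, [Mg] (held only in 7)
Why: Weinreb ketone synthesis, in which LiCl-mediated magnesium insertion (tolerant of ester-type phenol protection) gives the aryl nucleophile and the chelated tetrahedral adduct stops at the ketone level and shields C8 from enolisation until the quench.

Step 5
Reactants: 8 4-[(2R)-2-(4-allyl-2,6-dimethoxyphenoxy)propanoyl]-2,6-dimethoxyphenyl pivalate
Product: 9 4-[(1R,2R)-2-(4-allyl-2,6-dimethoxyphenoxy)-1-hydroxypropyl]-2,6-dimethoxyphenyl pivalate (threo)
Conditions: Li[HB(s-Bu)3] (lithium tri-sec-butylborohydride), THF, −78 °C; aq NH4Cl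
Reagents that add atoms: none
Why: Polar Felkin–Anh reduction, in which the aryloxy group at C8 stands perpendicular to the carbonyl group and the bulky, poorly chelating hydride enters anti to it past the C8 hydrogen, which should set C7 as R (threo, syn) while pivalate and allyl group stay inert at −78 °C.

Step 6
Reactants: 9 4-[(1R,2R)-2-(4-allyl-2,6-dimethoxyphenoxy)-1-hydroxypropyl]-2,6-dimethoxyphenyl pivalate
Product: 10 4-[(2R,3R)-7-allyl-5-methoxy-3-methyl-2,3-dihydro-1,4-benzodioxin-2-yl]-2,6-dimethoxyphenyl pivalate
Conditions: 3,6-di-tert-butyl-9-mesityl-10-phenylacridinium tetrafluoroborate (5 mol %), 4 Å MS, DCE/HFIP (4:1), 0.02 M, no base, 456 nm LEDs, N2, rt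
Reagents that add atoms: none
Why: Proposed new method: the excited acridinium takes one electron from ring A, the C7 hydroxyl adds to the methoxy-bearing C3' of the radical cation to give a mixed-ketal cyclohexadienyl radical, proton transfer to the geminal methoxy oxygen expels methanol, and the radical cation of 10 is reduced by the acridinyl radical or by a further molecule of 9, so that no external oxidant is consumed. The closest known reaction type is the cation-radical-accelerated nucleophilic aromatic substitution of alkoxyarenes under acridinium photoredox catalysis (known for azoles, amines, cyanide and fluoride), and the elementary step, ipso attack of an alcohol on an alkoxyarene radical cation, is that of anodic quinone ketal formation; the new element is a tethered secondary alcohol as nucleophile. The 1,4-dioxane ring closes by ortho attack, a 6-endo-trig closure with respect to the C3'–C4' bond of ring A. No stereocentre is made and neither the C7–O7 nor the C8–O8 bond is touched, so the threo (7R,8R) array of 9 should be carried into the trans (2R,3R) ring. Chemoselectivity between the two arenes is secured by the pivalate, which makes ring B the poorer donor and keeps C7 from ionising in HFIP, and no choice between C3' and C5' is needed because rotation about O8–C4' makes them equivalent. Attack at C3' has to win over 5-exo spiro attack at C4', which is expected because O8 is twisted out of conjugation by its two ortho neighbours, so that the hole sits on the in-plane methoxy-bearing carbons, and because only the C3' adduct holds a leaving group (methanol, taken up by the sieves) whose loss is not the reverse reaction.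

Step 7
Reactants: 10 4-[(2R,3R)-7-allyl-5-methoxy-3-methyl-2,3-dihydro-1,4-benzodioxin-2-yl]-2,6-dimethoxyphenyl pivalate
Product: 11 4-[(2R,3R)-7-allyl-5-methoxy-3-methyl-2,3-dihydro-1,4-benzodioxin-2-yl]-2,6-dimethoxyphenol (target)
Conditions: LiAlH4, THF, 0 °C; aq Rochelle salt
Reagents that add atoms: none
Why: Hydride cleavage of an aryl ester, fast at 0 °C, where the allyl group, the aryl ethers and both stereocentres should stay untouched and the aluminium phenoxide has no time to open the benzylic ether.

Compound list
1 | 4-allyl-2,6-dimethoxyphenol (methoxyeugenol) | C=CCc1cc(OC)c(O)c(OC)c1 | starting material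
2 | ethyl (S)-lactate | C[C@H](O)C(=O)OCC | starting material
3 | ethyl (2R)-2-(4-allyl-2,6-dimethoxyphenoxy)propanoate | C=CCc1cc(OC)c(O[C@H](C)C(=O)OCC)c(OC)c1 | intermediate
4 | (2R)-2-(4-allyl-2,6-dimethoxyphenoxy)-N-methoxy-N-methylpropanamide | C=CCc1cc(OC)c(O[C@H](C)C(=O)N(C)OC)c(OC)c1 | intermediate
5 | 4-bromo-2,6-dimethoxyphenol | COc1cc(Br)cc(OC)c1O | starting material
6 | 4-bromo-2,6-dimethoxyphenyl pivalate | COc1cc(Br)cc(OC)c1OC(=O)C(C)(C)C | intermediate
7 | [3,5-dimethoxy-4-(pivaloyloxy)phenyl]magnesium bromide (LiCl-solvated, not isolated) | COc1cc([Mg]Br)cc(OC)c1OC(=O)C(C)(C)C | intermediate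
8 | 4-[(2R)-2-(4-allyl-2,6-dimethoxyphenoxy)propanoyl]-2,6-dimethoxyphenyl pivalate | C=CCc1cc(OC)c(O[C@H](C)C(=O)c2cc(OC)c(OC(=O)C(C)(C)C)c(OC)c2)c(OC)c1 | intermediate
9 | 4-[(1R,2R)-2-(4-allyl-2,6-dimethoxyphenoxy)-1-hydroxypropyl]-2,6-dimethoxyphenyl pivalate (threo) | C=CCc1cc(OC)c(O[C@H](C)[C@H](O)c2cc(OC)c(OC(=O)C(C)(C)C)c(OC)c2)c(OC)c1 | intermediate
10 | 4-[(2R,3R)-7-allyl-5-methoxy-3-methyl-2,3-dihydro-1,4-benzodioxin-2-yl]-2,6-dimethoxyphenyl pivalate (trans) | C=CCc1cc(OC)c2c(c1)O[C@H](c1cc(OC)c(OC(=O)C(C)(C)C)c(OC)c1)[C@@H](C)O2 | intermediate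
11 | 4-[(2R,3R)-7-allyl-5-methoxy-3-methyl-2,3-dihydro-1,4-benzodioxin-2-yl]-2,6-dimethoxyphenol (trans) | C=CCc1cc(OC)c2c(c1)O[C@H](c1cc(OC)c(O)c(OC)c1)[C@@H](C)O2 | target

Total step count: 7. Longest linear sequence: 6 (steps 1, 2, 4, 5, 6, 7).

Steps most likely to fail

1. Step 6 (proposed new method). The hole may not stay on ring A long enough for closure. Several processes could each erode the step:
- back electron transfer;
- loss of a proton from the doubly activated allylic CH2 of the radical cation;
- C7–C8 fragmentation after hole transfer to ring B;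
- spiro attack at C4' followed by oxygen-to-oxygen aryl migration;
- inhibition by the more easily oxidised product.

The fallback makes the same O7–C3' bond by known chemistry, the palladium-catalysed intramolecular etherification of an aryl bromide (Buchwald–Hartwig type). It sets out from 2 and comes back at 10. Eugenol is ortho-brominated (NBS, cat. iPr2NH, CH2Cl2) to 4-allyl-2-bromo-6-methoxyphenol F1. Mitsunobu reaction with 2 as in step 1 gives ethyl (2R)-2-(4-allyl-2-bromo-6-methoxyphenoxy)propanoate F2, and aminolysis as in step 2 gives the bromo Weinreb amide F3. Addition of 7 as in step 4 gives the bromo ketone F4, and reduction as in step 5 gives the threo (1R,2R) bromo alcohol F5. Pd(OAc)2, 2-(di-tert-butylphosphino)-1,1'-binaphthyl, Cs2CO3, toluene, 70 °C should then close the dioxane ring to 10 with retention at both stereocentres.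

2. Step 5. Lithium may be held between the carbonyl oxygen, O8 and an ortho methoxy group, which would turn the facial selectivity toward the erythro series. The basic hydride may also enolise the ketone and erode C8. The fallback moves stereocontrol from the substrate to a catalyst. It is a Noyori asymmetric transfer hydrogenation of 8 with RuCl(p-cymene)[(S,S)-TsDPEN] in HCO2H/Et3N, in which the aryl/alkyl discrimination of the catalyst should fix C7 as R whatever the chelation (matched with the Felkin–Anh bias). It sets out from 8, comes back at 9 and makes no further compound (F0).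

3. Step 4. Magnesium insertion may be sluggish, acyl transfer from the pivalate to the organomagnesium may strip the protecting group, and deprotonation of 4 at C8 may compete with addition. The fallback postpones the protection and uses an unprotected dianion. It sets out from 5 and comes back at 8. Compound 5 is deprotonated with n-BuLi and exchanged with t-BuLi (2 equiv, THF, −78 °C) to the O,C-dilithio species F6. Addition of 4 gives, after the quench, the (R)-hydroxy ketone F7, and pivaloylation of its phenol (PivCl, Et3N, CH2Cl2, 0 °C) gives 8.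

Further compounds
F1 | step 6 | 4-allyl-2-bromo-6-methoxyphenol | C=CCc1cc(Br)c(O)c(OC)c1
F2 | step 6 | ethyl (2R)-2-(4-allyl-2-bromo-6-methoxyphenoxy)propanoate | C=CCc1cc(Br)c(O[C@H](C)C(=O)OCC)c(OC)c1
F3 | step 6 | (2R)-2-(4-allyl-2-bromo-6-methoxyphenoxy)-N-methoxy-N-methylpropanamide | C=CCc1cc(Br)c(O[C@H](C)C(=O)N(C)OC)c(OC)c1
F4 | step 6 | 4-[(2R)-2-(4-allyl-2-bromo-6-methoxyphenoxy)propanoyl]-2,6-dimethoxyphenyl pivalate | C=CCc1cc(Br)c(O[C@H](C)C(=O)c2cc(OC)c(OC(=O)C(C)(C)C)c(OC)c2)c(OC)c1
F5 | step 6 | 4-[(1R,2R)-2-(4-allyl-2-bromo-6-methoxyphenoxy)-1-hydroxypropyl]-2,6-dimethoxyphenyl pivalate | C=CCc1cc(Br)c(O[C@H](C)[C@H](O)c2cc(OC)c(OC(=O)C(C)(C)C)c(OC)c2)c(OC)c1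
F0 | step 5 | none | none
F6 | step 4 | lithium 4-lithio-2,6-dimethoxyphenoxide | [Li]Oc1c(OC)cc([Li])cc1OC
F7 | step 4 | (2R)-2-(4-allyl-2,6-dimethoxyphenoxy)-1-(4-hydroxy-3,5-dimethoxyphenyl)propan-1-one | C=CCc1cc(OC)c(O[C@H](C)C(=O)c2cc(OC)c(O)c(OC)c2)c(OC)c1
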